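The flasks below carry the same amounts of substrate and solid reagent as the two earlier runs and differ in the free catalyst charged.

in all of them: substrate 0.10 M
- autumn: solid reagent 0.20 M; free catalyst 0.26 mM; run made earlier
- midnight: solid reagent 0.20 M; free catalyst 0.71 mM; run made earlier
- elm: solid reagent 0.200 M; free catalyst 0.25 mM; time 2.0 min
- birch: solid reagent 0.200 M; free catalyst 0.50 mM; time 2.0 min
- maple: solid reagent 0.200 M; free catalyst 1.0 mM; time 2.0 min
- oak: solid reagent 0.200 M; free catalyst 2.0 mM; time 2.0 min

- autumn (time / s: target / %): 25.0: 4.7; 50.0: 9.3; 80.0: 15.4; 90.0: 14.4; 120: 15.7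
- midnight (time / s: target / %): 10.0: 4.4; 20.0: 10.3; 30.0: 14.5; 60.0: 29.9; 120: 41.0

(readings scatter by 1 percentage point)

1. [target] at the end for elm, birch, maple, oak, in this order
2. the course of these numbers from the first flask to the last (rises, then falls / hardly changes / falls all the way / falls, then rises / rises all the way)

Both earlier runs were read at 120 s, which is the asked time of 2.0 min, so we work with the fraction left: the share of the substrate charged that is not target then, 84.3 % in autumn and 59.0 % in midnight. We assume that each equal portion of catalyst multiplies this fraction by the same factor, which keeps c(target) below the charge. Together the two runs give 0.720 mM⁻¹ for the fall of the natural logarithm of the fraction left per unit of catalyst charged, which we call the catalyst exponent.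

Multiplying c(substrate) as charged by one minus the fraction left, we reckon c(target) at the end as 0.0165 M for elm, 0.0302 M for birch, 0.0513 M for maple and 0.0763 M for oak. Maple and oak each carry more catalyst than midnight, so for these two flasks the assumption is untested.

The forecast gave 0.0145 M, 0.028 M, 0.053 M and 0.085 M, higher than ours for oak, with the course rises all the way, on the ground that “Target should therefore scale with catalyst”.

The flasks give 0.0154 M, 0.0297 M, 0.0503 M and 0.0557 M; the course rises all the way.

    catalyst intermediate D → free catalyst + target (k = 7.80 s⁻¹)
    partner + free catalyst ⇌ catalyst intermediate A (K = 49.0 M⁻¹, k = 83.0 M⁻¹ s⁻¹)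
    solid reagent ⇌ partner, rate k3*(cs3 - [partner]) while solid is left; crystals form when [partner] > cs3 (solubility = 0.0630 M, k = 0.0640 s⁻¹)
    catalyst intermediate C ⇌ catalyst intermediate D (K = 34.0, k = 7.20 s⁻¹)
    partner + target → over-reaction product (k = 0.360 M⁻¹ s⁻¹)
    catalyst intermediate B → by-product + catalyst intermediate C (k = 7.30 s⁻¹)
    substrate + catalyst intermediate A → catalyst intermediate B (k = 100 M⁻¹ s⁻¹)
    partner → decomposed reagent (k = 0.0210 s⁻¹)

Oak ends at 0.0557 M, less than our 0.0763 M. At 2.00 min oak holds, in percent of the substrate charged, 55.7 % target, 44.1 % over-reaction product and 0.161 % substrate. Read from oak, the catalyst exponent is 0.408 mM⁻¹, smaller than the 0.720 mM⁻¹ carried over. Applied to maple, 0.720 mM⁻¹ gives a fraction left of 48.7 %, and at 2.00 min maple has 49.7 % of its substrate charge not as target, of which 38.5 % is over-reaction product and 11.1 % is substrate.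

The data are simulated with made-up constants; the scatter is artificial.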